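The plan cuts both O1–C2 bonds of the two rings C. Each of these bonds links a phenolic oxygen to the benzylic carbon that is the single stereocentre of a flavanone half, and the two O1 atoms coincide with the 4,4'-hydroxyls of a biphenyl whose 2,2',6,6'-oxygens become the 5- and 7-hydroxyls around the C6–C6'' bond. In one operation the dicaesium salt of 2,2',6,6'-tetrakis(benzyloxy)biphenyl-4,4'-diol opens two molecules of (R)-4-(4-bromophenyl)oxetan-2-one at the benzylic carbon with inversion, which sets both (S) centres and installs the propanoic acid arms that later close rings C. The precursors are thus a symmetrical protected biphenol and an enantioenriched β-lactone whose bromine masks the 4'-hydroxyl.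

Key step: step 7

Assumption: the target structure assigns no configuration to the C6–C6'' axis, so 15 to 17 may be handled as mixtures of rotamers about that axis; all of them carry the same (S) centres and lead to 18.

Step 1
Reactants: 1 3,5-bis(benzyloxy)phenol
Product: 2 [3,5-bis(benzyloxy)phenoxy]tri(propan-2-yl)silane
Conditions: TIPSCl, imidazole, DMF, rt
Reagents that add atoms: chlorotri(propan-2-yl)silane (TIPSCl), CC(C)[Si](Cl)(C(C)C)C(C)C
Why: Standard silylation of a phenol with a bulky silyl chloride and imidazole; the silyl ether masks the future O1 oxygen, withstands n-BuLi and, being bulky and poorly coordinating, shields the two ring C–H bonds next to it.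

Step 2
Reactants: 2 [3,5-bis(benzyloxy)phenoxy]tri(propan-2-yl)silane (2 equiv)
Product: 4 2,2',6,6'-tetrakis(benzyloxy)-4,4'-bis(triisopropylsilyloxy)biphenyl, via aryllithium 3 (not isolated)
Conditions: n-BuLi (1.05 equiv per 2), THF, 0 °C; then FeCl3 (1.1 equiv per 2), −78 °C to rt
Reagents that add atoms: none
Why: Directed ortho-metalation puts lithium on the ring carbon flanked by both benzyloxy oxygens (ring deprotonation between two ethers by n-BuLi at 0 °C should outrun benzylic deprotonation and Wittig rearrangement), and FeCl3 then oxidises the aryllithium so that two aryl groups, one from each of two molecules of 2, join in an oxidative homocoupling that forms the tetra-ortho-substituted biaryl bond at a fixed position without an aryl halide.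

Step 3
Reactants: 4 2,2',6,6'-tetrakis(benzyloxy)-4,4'-bis(triisopropylsilyloxy)biphenyl
Product: 5 2,2',6,6'-tetrakis(benzyloxy)biphenyl-4,4'-diol
Conditions: Bu4NF, AcOH, THF, 0 °C to rt
Reagents that add atoms: none
Why: Fluoride-induced cleavage of the two aryl silyl ethers, buffered with acetic acid, should free only the 4,4'-oxygens because benzyl ethers are inert to fluoride.

Step 4
Reactants: 6 ethyl 3-(4-bromophenyl)-3-oxopropanoate
Product: 7 ethyl (3R)-3-(4-bromophenyl)-3-hydroxypropanoate
Conditions: H2 (4 atm), RuCl2[(S)-BINAP] (0.5 mol %), EtOH, 80 °C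
Reagents that add atoms: none
Why: Noyori asymmetric hydrogenation of a β-keto ester, in which the ester carbonyl chelates ruthenium and the (S)-ligand should deliver hydride to the face that gives the (R)-carbinol (R because the aryl group outranks CH2CO2Et), while the aryl bromide is not reduced by this catalyst.

Step 5
Reactants: 7 ethyl (3R)-3-(4-bromophenyl)-3-hydroxypropanoate
Product: 8 (3R)-3-(4-bromophenyl)-3-hydroxypropanoic acid
Conditions: LiOH, THF/H2O, 0 °C; then aq. HCl
Reagents that add atoms: lithium hydroxide (its oxygen enters the carboxyl group), [Li+].[OH-]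
Why: Saponification touches the ester only, the carbinol centre is not involved, the low temperature is chosen to avoid β-elimination to the cinnamate, and the crystalline acid offers a point at which enantiomeric purity could be raised by recrystallisation if needed.

Step 6
Reactants: 8 (3R)-3-(4-bromophenyl)-3-hydroxypropanoic acid
Product: 10 (4R)-4-(4-bromophenyl)oxetan-2-one, via mixed sulfonic anhydride 9 (not isolated)
Conditions: PhSO2Cl, pyridine, 0 °C
Reagents that add atoms: none
Why: Carboxyl-activating β-lactonisation, in which the carboxylate becomes a mixed sulfonic anhydride and the hydroxyl closes the four-membered ring at the acyl carbon (4-exo-trig), so the C–O bond at the stereocentre is never broken and the (R) configuration is retained.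

Step 7
Reactants: 5 2,2',6,6'-tetrakis(benzyloxy)biphenyl-4,4'-diol; 10 (4R)-4-(4-bromophenyl)oxetan-2-one (2.4 equiv)
Product: 12 (3S,3'S)-3,3'-{[2,2',6,6'-tetrakis(benzyloxy)biphenyl-4,4'-diyl]bis(oxy)}bis[3-(4-bromophenyl)propanoic acid], via dicaesium bisphenoxide 11 (not isolated)
Conditions: Cs2CO3 (2.0 equiv), DMF, rt; then 10, 0 °C to rt; then 1 M HCl
Reagents that add atoms: none
Why: Each caesium phenoxide of 11 attacks C4 of a lactone molecule from the side opposite the ring oxygen (SN2 at the benzylic carbon, alkyl–oxygen cleavage), and the strain of the four-membered ring drives the carboxylate out, so two O1–C2 bonds form and no ring closes. The closest known reaction type is the opening of β-propiolactone by phenoxides to 3-aryloxypropanoic acids, together with the invertive SN2 opening of 4-substituted β-lactones by other soft nucleophiles. Both new stereocentres are controlled by the lactone alone: inversion of its (R) centre gives (S) in each arm, and since the biphenol is achiral and the two alkylations are remote, no matching problem arises. The step needs alkyl–oxygen rather than acyl–oxygen attack; a loosely paired caesium phenoxide in DMF favours the former, and any aryl ester formed by acyl attack carries a β-alkoxide that can re-close to the lactone, whereas the carboxylate from alkyl attack cannot return. It also needs clean inversion, which the electron-poor 4-bromophenyl group secures by disfavouring ionisation of the benzylic carbon (the path to racemic ether or to decarboxylation). Site selectivity is built into 5, whose only free oxygens are the 4,4'-hydroxyls para to the biaryl bond.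

Step 8
Reactants: 12 (3S,3'S)-3,3'-{[2,2',6,6'-tetrakis(benzyloxy)biphenyl-4,4'-diyl]bis(oxy)}bis[3-(4-bromophenyl)propanoic acid]
Product: 13 (3S,3'S)-3,3'-{[2,2',6,6'-tetrakis(benzyloxy)biphenyl-4,4'-diyl]bis(oxy)}bis{3-[4-(4,4,5,5-tetramethyl-1,3,2-dioxaborolan-2-yl)phenyl]propanoic acid}
Conditions: B2pin2, Pd(dppf)Cl2 (5 mol %), KOAc (excess), DMSO, 80 °C; then aq. citric acid
Reagents that add atoms: bis(pinacolato)diboron (B2pin2), CC1(C)OB(OC1(C)C)B1OC(C)(C)C(C)(C)O1
Why: Miyaura borylation (zerovalent palladium inserts into C–Br, acetate-assisted transmetalation with B2pin2, reductive elimination) is placed before ring closure because in 12 each stereocentre sits β to a potassium carboxylate that cannot enolise and eliminate under acetate, whereas a closed flavanone could open to a chalcone under the same base.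

Step 9
Reactants: 13 (3S,3'S)-3,3'-{[2,2',6,6'-tetrakis(benzyloxy)biphenyl-4,4'-diyl]bis(oxy)}bis{3-[4-(4,4,5,5-tetramethyl-1,3,2-dioxaborolan-2-yl)phenyl]propanoic acid}
Product: 15 (2S,2'S)-5,5',7,7'-tetrakis(benzyloxy)-2,2'-bis[4-(4,4,5,5-tetramethyl-1,3,2-dioxaborolan-2-yl)phenyl]-[6,6'-bichromane]-4,4'-dione, via bis(mixed trifluoroacetic anhydride) 14 (not isolated)
Conditions: TFAA (6 equiv), CH2Cl2, 0 °C to rt
Reagents that add atoms: none
Why: Intramolecular Friedel–Crafts acylation through the mixed trifluoroacetic anhydride closes each six-membered ring C at the ring carbon ortho to O1, which three oxygens activate; the two ortho carbons of each ring are equivalent, so only the 6,6''-linked bis-chromanone can arise, and the boryl-substituted aryl group, which is not electron-rich, should keep the benzylic ether from ionising in the acid medium.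

Step 10
Reactants: 15 (2S,2'S)-5,5',7,7'-tetrakis(benzyloxy)-2,2'-bis[4-(4,4,5,5-tetramethyl-1,3,2-dioxaborolan-2-yl)phenyl]-[6,6'-bichromane]-4,4'-dione
Product: 17 (2S,2'S)-5,5',7,7'-tetrakis(benzyloxy)-2,2'-bis(4-hydroxyphenyl)-[6,6'-bichromane]-4,4'-dione, via bis(aryl borate) 16 (not isolated)
Conditions: KHSO5 (as 2KHSO5·KHSO4·K2SO4), acetone/H2O, 0 °C, 15 min; then aq. Na2S2O3
Reagents that add atoms: potassium peroxymonosulfate (KHSO5), [K+].[O-]S(=O)(=O)OO
Why: Peroxide oxidation of an arylboronic ester (aryl shift from boron to oxygen, then hydrolysis of the borate) is run in weakly acidic aqueous acetone, so the newly released 4'-phenols never meet a base that could open ring C through a quinone methide or chalcone and erode C2.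

Step 11
Reactants: 17 (2S,2'S)-5,5',7,7'-tetrakis(benzyloxy)-2,2'-bis(4-hydroxyphenyl)-[6,6'-bichromane]-4,4'-dione
Product: 18 succedaneaflavanone, (2S,2'S)-5,5',7,7'-tetrahydroxy-2,2'-bis(4-hydroxyphenyl)-[6,6'-bichromane]-4,4'-dione
Conditions: H2 (1 atm), 10% Pd/C, EtOAc/MeOH, rt
Reagents that add atoms: none
Why: Hydrogenolysis of the four benzyl aryl ethers on palladium is neutral and, at low pressure and with the reaction stopped at full debenzylation, should spare the ring C carbonyl and the cyclic O1–C2 bond, so both (S) centres reach the target unchanged.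

Compound list
1 | 3,5-bis(benzyloxy)phenol | Oc1cc(OCc2ccccc2)cc(OCc2ccccc2)c1 | starting material
2 | [3,5-bis(benzyloxy)phenoxy]tri(propan-2-yl)silane | CC(C)[Si](Oc1cc(OCc2ccccc2)cc(OCc2ccccc2)c1)(C(C)C)C(C)C | intermediate
3 | [2,6-bis(benzyloxy)-4-(triisopropylsilyloxy)phenyl]lithium (not isolated) | [Li]c1c(OCc2ccccc2)cc(O[Si](C(C)C)(C(C)C)C(C)C)cc1OCc1ccccc1 | intermediate
4 | 2,2',6,6'-tetrakis(benzyloxy)-4,4'-bis(triisopropylsilyloxy)biphenyl | CC(C)[Si](Oc1cc(OCc2ccccc2)c(-c2c(OCc3ccccc3)cc(O[Si](C(C)C)(C(C)C)C(C)C)cc2OCc2ccccc2)c(OCc2ccccc2)c1)(C(C)C)C(C)C | intermediate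
5 | 2,2',6,6'-tetrakis(benzyloxy)biphenyl-4,4'-diol | Oc1cc(OCc2ccccc2)c(-c2c(OCc3ccccc3)cc(O)cc2OCc2ccccc2)c(OCc2ccccc2)c1 | intermediate
6 | ethyl 3-(4-bromophenyl)-3-oxopropanoate | CCOC(=O)CC(=O)c1ccc(Br)cc1 | starting material
7 | ethyl (3R)-3-(4-bromophenyl)-3-hydroxypropanoate | CCOC(=O)C[C@@H](O)c1ccc(Br)cc1 | intermediate
8 | (3R)-3-(4-bromophenyl)-3-hydroxypropanoic acid | OC(=O)C[C@@H](O)c1ccc(Br)cc1 | intermediate
9 | benzenesulfonic (3R)-3-(4-bromophenyl)-3-hydroxypropanoic anhydride (not isolated) | O=C(C[C@@H](O)c1ccc(Br)cc1)OS(=O)(=O)c1ccccc1 | intermediate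
10 | (4R)-4-(4-bromophenyl)oxetan-2-one | O=C1C[C@H](c2ccc(Br)cc2)O1 | intermediate
11 | dicaesium 2,2',6,6'-tetrakis(benzyloxy)biphenyl-4,4'-diolate (not isolated) | [Cs+].[Cs+].[O-]c1cc(OCc2ccccc2)c(-c2c(OCc3ccccc3)cc([O-])cc2OCc2ccccc2)c(OCc2ccccc2)c1 | intermediate
12 | (3S,3'S)-3,3'-{[2,2',6,6'-tetrakis(benzyloxy)biphenyl-4,4'-diyl]bis(oxy)}bis[3-(4-bromophenyl)propanoic acid] | OC(=O)C[C@@H](c1ccc(Br)cc1)Oc1cc(OCc2ccccc2)c(-c2c(OCc3ccccc3)cc(O[C@@H](CC(O)=O)c3ccc(Br)cc3)cc2OCc2ccccc2)c(OCc2ccccc2)c1 | intermediate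
13 | (3S,3'S)-3,3'-{[2,2',6,6'-tetrakis(benzyloxy)biphenyl-4,4'-diyl]bis(oxy)}bis{3-[4-(4,4,5,5-tetramethyl-1,3,2-dioxaborolan-2-yl)phenyl]propanoic acid} | OC(=O)C[C@@H](c1ccc(cc1)B1OC(C)(C)C(C)(C)O1)Oc1cc(OCc2ccccc2)c(-c2c(OCc3ccccc3)cc(O[C@@H](CC(O)=O)c3ccc(cc3)B3OC(C)(C)C(C)(C)O3)cc2OCc2ccccc2)c(OCc2ccccc2)c1 | intermediate
14 | bis(trifluoroacetic) mixed anhydride of diacid 13 (not isolated) | FC(F)(F)C(=O)OC(=O)C[C@@H](c1ccc(cc1)B1OC(C)(C)C(C)(C)O1)Oc1cc(OCc2ccccc2)c(-c2c(OCc3ccccc3)cc(O[C@@H](CC(=O)OC(=O)C(F)(F)F)c3ccc(cc3)B3OC(C)(C)C(C)(C)O3)cc2OCc2ccccc2)c(OCc2ccccc2)c1 | intermediate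
15 | (2S,2'S)-5,5',7,7'-tetrakis(benzyloxy)-2,2'-bis[4-(4,4,5,5-tetramethyl-1,3,2-dioxaborolan-2-yl)phenyl]-[6,6'-bichromane]-4,4'-dione | O=C1C[C@@H](c2ccc(cc2)B2OC(C)(C)C(C)(C)O2)Oc2cc(OCc3ccccc3)c(-c3c(OCc4ccccc4)cc4c(c3OCc3ccccc3)C(=O)C[C@@H](c3ccc(cc3)B3OC(C)(C)C(C)(C)O3)O4)c(OCc3ccccc3)c21 | intermediate
16 | bis(aryl pinacol borate) of 17, each 4'-oxygen bound to the dioxaborolane boron (not isolated) | O=C1C[C@@H](c2ccc(OB3OC(C)(C)C(C)(C)O3)cc2)Oc2cc(OCc3ccccc3)c(-c3c(OCc4ccccc4)cc4c(c3OCc3ccccc3)C(=O)C[C@@H](c3ccc(OB5OC(C)(C)C(C)(C)O5)cc3)O4)c(OCc3ccccc3)c21 | intermediate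
17 | (2S,2'S)-5,5',7,7'-tetrakis(benzyloxy)-2,2'-bis(4-hydroxyphenyl)-[6,6'-bichromane]-4,4'-dione | O=C1C[C@@H](c2ccc(O)cc2)Oc2cc(OCc3ccccc3)c(-c3c(OCc4ccccc4)cc4c(c3OCc3ccccc3)C(=O)C[C@@H](c3ccc(O)cc3)O4)c(OCc3ccccc3)c21 | intermediate
18 | succedaneaflavanone, (2S,2'S)-5,5',7,7'-tetrahydroxy-2,2'-bis(4-hydroxyphenyl)-[6,6'-bichromane]-4,4'-dione | O=C1C[C@@H](c2ccc(O)cc2)Oc2cc(O)c(-c3c(O)cc4c(c3O)C(=O)C[C@@H](c3ccc(O)cc3)O4)c(O)c21 | target

Total step count: 11 steps.
Longest linear sequence: 8 steps (1 → 2 → 4 → 5 → 12 → 13 → 15 → 17 → 18; the lactone branch 6 → 7 → 8 → 10 is equally long up to the key step).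

Steps most likely to fail

Step 7. The phenoxide may attack the acyl carbon, and the resulting aryl ester may then eliminate. The lactone may also be opened by base to the cinnamate. In either case etherification would stop after one arm or not start. Fallback: the same two O1–C2 bonds are made by a double Mitsunobu etherification (PPh3, DIAD, toluene, 0 °C) of biphenol 5 with hydroxy ester 7. This also inverts the (R) carbinol and should give diethyl (3S,3'S)-3,3'-{[2,2',6,6'-tetrakis(benzyloxy)biphenyl-4,4'-diyl]bis(oxy)}bis[3-(4-bromophenyl)propanoate] F1. Hydrolysis of F1 (LiOH, aq. THF, 0 °C) returns to diacid 12.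

Step 9. Acid-promoted ionisation of the benzylic C–O bond, protodeboronation, or trifluoroacetylation of the electron-rich ring may compete with closure of the second ring. Fallback: the order of events is changed. Dibromide 12 is cyclised first (TFAA, CH2Cl2, 0 °C), where bromine deactivates the benzylic carbon most strongly and no C–B bond is at stake. This should give (2S,2'S)-5,5',7,7'-tetrakis(benzyloxy)-2,2'-bis(4-bromophenyl)-[6,6'-bichromane]-4,4'-dione F2. F2 is then borylated (Pd(dppf)Cl2, B2pin2, KOAc, dioxane, 80 °C, shortest possible time) and rejoins the route at 15. The price is that the closed ring C meets acetate while hot.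

Step 2. The iron-mediated dimerisation of the hindered aryllithium may be outrun by its protonation or by over-oxidation of the electron-rich ring, so that 2 is returned or degraded. Fallback: the homocoupling is replaced by a cross-coupling of two partners, each made from 2 through aryllithium 3 in a separate run. Trapping with I2 should give [3,5-bis(benzyloxy)-4-iodophenoxy]tri(propan-2-yl)silane F3. Trapping with 2-isopropoxy-4,4,5,5-tetramethyl-1,3,2-dioxaborolane should give [3,5-bis(benzyloxy)-4-(4,4,5,5-tetramethyl-1,3,2-dioxaborolan-2-yl)phenoxy]tri(propan-2-yl)silane F4. Suzuki–Miyaura cross-coupling of F3 with F4 (Pd(OAc)2, SPhos, K3PO4, toluene/H2O, 100 °C) forms the same biaryl bond and returns to 4.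

Further compounds
F1 | step 7 | diethyl (3S,3'S)-3,3'-{[2,2',6,6'-tetrakis(benzyloxy)biphenyl-4,4'-diyl]bis(oxy)}bis[3-(4-bromophenyl)propanoate] | CCOC(=O)C[C@@H](c1ccc(Br)cc1)Oc1cc(OCc2ccccc2)c(-c2c(OCc3ccccc3)cc(O[C@@H](CC(=O)OCC)c3ccc(Br)cc3)cc2OCc2ccccc2)c(OCc2ccccc2)c1
F2 | step 9 | (2S,2'S)-5,5',7,7'-tetrakis(benzyloxy)-2,2'-bis(4-bromophenyl)-[6,6'-bichromane]-4,4'-dione | O=C1C[C@@H](c2ccc(Br)cc2)Oc2cc(OCc3ccccc3)c(-c3c(OCc4ccccc4)cc4c(c3OCc3ccccc3)C(=O)C[C@@H](c3ccc(Br)cc3)O4)c(OCc3ccccc3)c21
F3 | step 2 | [3,5-bis(benzyloxy)-4-iodophenoxy]tri(propan-2-yl)silane | CC(C)[Si](Oc1cc(OCc2ccccc2)c(I)c(OCc2ccccc2)c1)(C(C)C)C(C)C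
F4 | step 2 | [3,5-bis(benzyloxy)-4-(4,4,5,5-tetramethyl-1,3,2-dioxaborolan-2-yl)phenoxy]tri(propan-2-yl)silane | CC(C)[Si](Oc1cc(OCc2ccccc2)c(B2OC(C)(C)C(C)(C)O2)c(OCc2ccccc2)c1)(C(C)C)C(C)C
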